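**Retrosynthetic overview**

1. Ring B oxidation pattern last: the 6β‑hydroxy‑8‑en‑7‑one comes from a Δ7 6β‑allylic alcohol by a singlet‑oxygen ene reaction and dehydration; the 6β‑OH comes from α‑face hydride reduction of a 7‑en‑6‑one.
2. The β‑hydroxy‑γ‑lactone is carried as a 2‑tert‑butyl‑1,3‑dioxolan‑4‑one with a CH2CO2Et arm and is unmasked by the same hydride step.
3. Key disconnection: C11–C12 and C13–C14 in one photoredox radical relay joining the C11 radical from saponified (+)‑sclareolide (loss of CO2), a lactic‑acid‑derived methylene dioxolanone and ethyl diazoacetate.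
4. Stereocentres: C5 and C10 are bought in sclareolide; C13 is relayed from (R)‑lactic acid through the tert‑butyl acetal carbon; C6 is set by substrate control.
5. Ring order: rings A and B are bought; the dioxolanone ring is made first (steps 1–2), the lactone ring in step 6, ring B unsaturation and oxygenation in steps 4–7.

Assumption: positions are cited in labdane numbering (C17 = methyl on C8; C15 = lactone carbonyl; C16 = lactone OCH2), and (R)‑lactic acid, (+)‑sclareolide, pivalaldehyde and ethyl diazoacetate are bought.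

**Route**

Step 1
Reactants: 1 (R)-lactic acid
Product: 2 (2R,5R)-2-tert-butyl-5-methyl-1,3-dioxolan-4-one
Conditions: t-BuCHO, TsOH·H2O (cat.), H2SO4 (cat.), pentane, reflux, Dean–Stark; recrystallization from Et2O/pentane, −78 °C
Reagents that add atoms: pivalaldehyde CC(C)(C)C=O
Why: Acid-catalysed acetalization (Seebach self-regeneration-of-stereocentres acetal) in which the lactic acid stereocentre directs the new acetal carbon to the cis (2R,5R) isomer under thermodynamic control, upgraded by crystallization.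

Step 2
Reactants: 2 (2R,5R)-2-tert-butyl-5-methyl-1,3-dioxolan-4-one
Product: 4 (2R)-2-tert-butyl-5-methylidene-1,3-dioxolan-4-one, via tertiary bromide 3 (not isolated)
Conditions: NBS, AIBN (cat.), PhCF3, 80 °C; then Et3N, 0 °C to rt
Reagents that add atoms: none
Why: Wohl–Ziegler radical bromination of the captodative C5–H followed by E2 dehydrobromination, which erases the C5 stereocentre and leaves the chirality stored at the acetal carbon (2R).

Step 3
Reactants: 5 (+)-sclareolide; 4 (2R)-2-tert-butyl-5-methylidene-1,3-dioxolan-4-one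
Product: 7 ethyl 2-[(2R,4S)-2-tert-butyl-4-{2-[(1R,2R,4aS,8aS)-2-hydroxy-2,5,5,8a-tetramethyldecahydronaphthalen-1-yl]ethyl}-5-oxo-1,3-dioxolan-4-yl]acetate, via cesium hydroxy-carboxylate 6 (not isolated)
Conditions: 5 (1.3 equiv), CsOH·H2O, MeOH/H2O, 60 °C, then dry; 4 (1.0 equiv), ethyl diazoacetate (4 equiv), Ir[dF(CF3)ppy]2(dtbbpy)PF6 (2 mol%), H2O (10 equiv), DMSO, 450 nm LEDs, 25 °C
Reagents that add atoms: ethyl diazoacetate CCOC(=O)C=[N+]=[N-]
Why: Proposed new method: a three-component radical relay in which the photoexcited iridium catalyst oxidizes carboxylate 6 (loss of CO2), the unstabilized primary C11 radical is trapped fastest by the exocyclic CH2 of captodative alkene 4 (C11–C12 bond), the resulting persistent dioxolanonyl C13 radical adds to the diazo carbon of ethyl diazoacetate on the face anti to the tert-butyl group with loss of N2 (C13–C14 bond, quaternary 13S centre controlled by the lactate-derived acetal carbon), and the α-ester radical is reduced by the reduced photocatalyst and protonated; the closest known reaction types are photoredox decarboxylative Giese addition to Beckwith/Karady-type methylene heterocycles and carbon-radical addition to diazo esters with N2 loss.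

Step 4
Reactants: 7 ethyl 2-[(2R,4S)-2-tert-butyl-4-{2-[(1R,2R,4aS,8aS)-2-hydroxy-2,5,5,8a-tetramethyldecahydronaphthalen-1-yl]ethyl}-5-oxo-1,3-dioxolan-4-yl]acetate
Product: 8 ethyl 2-[(2R,4S)-2-tert-butyl-5-oxo-4-{2-[(1S,4aS,8aS)-2,5,5,8a-tetramethyl-1,4,4a,5,6,7,8,8a-octahydronaphthalen-1-yl]ethyl}-1,3-dioxolan-4-yl]acetate
Conditions: Martin sulfurane, CH2Cl2, −40 to 0 °C
Reagents that add atoms: none
Why: E1-type dehydration through the alkoxysulfonium ion pair (Martin sulfurane), where kinetic loss of the accessible axial 7α-H from the C8 cation, as in drimenyl-type cyclization terminations, gives mainly the trisubstituted Δ7 alkene and creates no stereocentre.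

Step 5
Reactants: 8 ethyl 2-[(2R,4S)-2-tert-butyl-5-oxo-4-{2-[(1S,4aS,8aS)-2,5,5,8a-tetramethyl-1,4,4a,5,6,7,8,8a-octahydronaphthalen-1-yl]ethyl}-1,3-dioxolan-4-yl]acetate
Product: 9 ethyl 2-[(2R,4S)-2-tert-butyl-5-oxo-4-{2-[(1S,4aS,8aR)-2,5,5,8a-tetramethyl-4-oxo-1,4,4a,5,6,7,8,8a-octahydronaphthalen-1-yl]ethyl}-1,3-dioxolan-4-yl]acetate
Conditions: CrO3, 3,5-dimethylpyrazole, CH2Cl2, −20 °C
Reagents that add atoms: chromium trioxide O=[Cr](=O)=O
Why: Allylic oxidation with the CrO3·3,5-dimethylpyrazole complex, which converts the allylic CH2 (C6) next to the CH end of the trisubstituted alkene into the conjugated ketone as in Δ5-steroid to 7-ketone oxidations, with no stereocentre formed and the acetal and ester inert.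

Step 6
Reactants: 9 ethyl 2-[(2R,4S)-2-tert-butyl-5-oxo-4-{2-[(1S,4aS,8aR)-2,5,5,8a-tetramethyl-4-oxo-1,4,4a,5,6,7,8,8a-octahydronaphthalen-1-yl]ethyl}-1,3-dioxolan-4-yl]acetate
Product: 11 (13S)-6β,13-dihydroxylabd-7-en-15,16-olide, via diol ester 10 (not isolated)
Conditions: NaBH4, CeCl3·7H2O, EtOH/THF, −20 °C to rt; aq. NH4Cl
Reagents that add atoms: none
Why: Luche-type hydride reduction in which hydride adds to the C6 ketone from the α face because the β face is shielded by the syn-axial C10 and C4β methyl groups (axial 6β-alcohol), while the activated acylal carbonyl of the dioxolanone is reduced to the primary alcohol with loss of pivalaldehyde and the diol ester lactonizes (5-exo-trig) without touching C13.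

Step 7
Reactants: 11 (13S)-6β,13-dihydroxylabd-7-en-15,16-olide
Product: 14 (13S)-6β,13-dihydroxy-7-oxolabd-8-en-15,16-olide, via allylic hydroperoxide 12 (not isolated), via peracetate 13 (not isolated)
Conditions: O2, tetraphenylporphyrin (cat.), white LEDs, Ac2O (2 equiv), pyridine/CH2Cl2, 0 °C
Reagents that add atoms: dioxygen O=O
Why: Schenck ene reaction then Kornblum–DeLaMare-type elimination, in which singlet oxygen adds to C7 from the less hindered α face with suprafacial abstraction of the pseudo-axial 9α-H (the 6α-H is pseudo-equatorial and geminal to OH) so that the double bond moves to C8–C9, and the peracetate formed in situ eliminates to the C7 ketone without affecting C6 or C13.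

**Compound list**

1 | (R)-lactic acid, (2R)-2-hydroxypropanoic acid | C[C@@H](O)C(O)=O | starting material
2 | (2R,5R)-2-tert-butyl-5-methyl-1,3-dioxolan-4-one (cis) | C[C@H]1O[C@@H](C(C)(C)C)OC1=O | intermediate
3 | (2S,5S)-5-bromo-2-tert-butyl-5-methyl-1,3-dioxolan-4-one (Br trans to tert-butyl) | C[C@@]1(Br)O[C@@H](C(C)(C)C)OC1=O | intermediate
4 | (2R)-2-tert-butyl-5-methylidene-1,3-dioxolan-4-one | C=C1O[C@@H](C(C)(C)C)OC1=O | intermediate
5 | (+)-sclareolide, (3aR,5aS,9aS,9bR)-3a,6,6,9a-tetramethyldecahydronaphtho[2,1-b]furan-2(1H)-one | C[C@@]12CC[C@H]3C(C)(C)CCC[C@]3(C)[C@H]1CC(=O)O2 | starting material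
6 | cesium 2-[(1R,2R,4aS,8aS)-2-hydroxy-2,5,5,8a-tetramethyldecahydronaphthalen-1-yl]acetate | C[C@@]1(O)CC[C@H]2C(C)(C)CCC[C@]2(C)[C@H]1CC(=O)[O-].[Cs+] | intermediate
7 | ethyl 2-[(2R,4S)-2-tert-butyl-4-{2-[(1R,2R,4aS,8aS)-2-hydroxy-2,5,5,8a-tetramethyldecahydronaphthalen-1-yl]ethyl}-5-oxo-1,3-dioxolan-4-yl]acetate (8α-OH; CH2CO2Et trans to tert-butyl) | C[C@@]1(O)CC[C@H]2C(C)(C)CCC[C@]2(C)[C@H]1CC[C@@]3(CC(=O)OCC)O[C@@H](C(C)(C)C)OC3=O | intermediate
8 | ethyl 2-[(2R,4S)-2-tert-butyl-5-oxo-4-{2-[(1S,4aS,8aS)-2,5,5,8a-tetramethyl-1,4,4a,5,6,7,8,8a-octahydronaphthalen-1-yl]ethyl}-1,3-dioxolan-4-yl]acetate (Δ7; 5α-H, 9α-H) | CC1=CC[C@H]2C(C)(C)CCC[C@]2(C)[C@H]1CC[C@@]3(CC(=O)OCC)O[C@@H](C(C)(C)C)OC3=O | intermediate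
9 | ethyl 2-[(2R,4S)-2-tert-butyl-5-oxo-4-{2-[(1S,4aS,8aR)-2,5,5,8a-tetramethyl-4-oxo-1,4,4a,5,6,7,8,8a-octahydronaphthalen-1-yl]ethyl}-1,3-dioxolan-4-yl]acetate (7-en-6-one) | CC1=CC(=O)[C@H]2C(C)(C)CCC[C@]2(C)[C@H]1CC[C@@]3(CC(=O)OCC)O[C@@H](C(C)(C)C)OC3=O | intermediate
10 | ethyl (13S)-6β,13,16-trihydroxylabd-7-en-15-oate | CC1=C[C@@H](O)[C@H]2C(C)(C)CCC[C@]2(C)[C@H]1CC[C@@](O)(CO)CC(=O)OCC | intermediate
11 | (13S)-6β,13-dihydroxylabd-7-en-15,16-olide | CC1=C[C@@H](O)[C@H]2C(C)(C)CCC[C@]2(C)[C@H]1CC[C@@]3(O)COC(=O)C3 | intermediate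
12 | (13S)-7α-hydroperoxy-6β,13-dihydroxylabd-8-en-15,16-olide | CC1=C(CC[C@@]3(O)COC(=O)C3)[C@@]2(C)CCCC(C)(C)[C@@H]2[C@H](O)[C@H]1OO | intermediate
13 | (13S)-7α-acetylperoxy-6β,13-dihydroxylabd-8-en-15,16-olide | CC1=C(CC[C@@]3(O)COC(=O)C3)[C@@]2(C)CCCC(C)(C)[C@@H]2[C@H](O)[C@H]1OOC(C)=O | intermediate
14 | (13S)-6β,13-dihydroxy-7-oxolabd-8-en-15,16-olide (CNP0324736.2) | CC1=C(CC[C@@]2(O)COC(=O)C2)[C@@]2(C)CCCC(C)(C)[C@@H]2[C@H](O)C1=O | target

**Step count and risks**

Total step count: 7. Longest linear sequence: 7 steps from (R)-lactic acid (5 from sclareolide, which enters at step 3).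

The three steps most likely to fail:

Step 3, the proposed radical relay. The C13 radical may be reduced before it meets the diazo ester, the α-ester radical may take up a second diazo ester, or the diazo ester may decompose by sensitization. The fallback uses only known chemistry, sets out from 6 and 4 and comes back at 7. 6 and 4 are irradiated with the same iridium photocatalyst in DMSO/H2O without the diazo ester. This ordinary decarboxylative Giese addition, with protonation anti to the tert-butyl group, gives (2R,5R)-2-tert-butyl-5-{2-[(1R,2R,4aS,8aS)-2-hydroxy-2,5,5,8a-tetramethyldecahydronaphthalen-1-yl]ethyl}-1,3-dioxolan-4-one F1. F1 is then deprotonated with LiN(iPr)2 (2.2 equiv, THF/DMPU, −78 °C) and the enolate is alkylated with ethyl bromoacetate anti to the tert-butyl group (Seebach alkylation), which gives 7.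

Step 4, the dehydration. The exocyclic Δ8(17) and tetrasubstituted Δ8 isomers may form alongside the Δ7 alkene, and the C8 cation may be captured by the acetal oxygen on C13. The fallback sets out from 7 and comes back at 8 by a base-mediated elimination followed by a catalytic isomerization. SOCl2/pyridine in CH2Cl2 at −78 °C eliminates the equatorial chlorosulfite through the methyl hydrogens (E2) to ethyl 2-[(2R,4S)-2-tert-butyl-4-{2-[(1S,4aS,8aS)-5,5,8a-trimethyl-2-methylidenedecahydronaphthalen-1-yl]ethyl}-5-oxo-1,3-dioxolan-4-yl]acetate F2. A cobalt hydride hydrogen-atom-transfer isomerization then moves the double bond by one position to give 8; the conditions are chloro[N,N′-bis(3,5-di-tert-butylsalicylidene)-1,1,2,2-tetramethylethylenediaminato]cobalt (3 mol%), PhSiH3 (6 mol%), benzene, rt, with AgNO3–silica chromatography if some Δ8 isomer appears.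

Step 7, the photo-oxygenation. The ene reaction may take a methyl hydrogen and give the exocyclic alkene, the tetrasubstituted allylic hydroperoxide may react with a second singlet oxygen, or the 6β-OH may be acetylated. The fallback avoids singlet oxygen, sets out from 11 and comes back at 14.
- VO(acac)2 (cat.)/t-BuOOH in CH2Cl2 at 0 °C epoxidizes syn to the 6β-OH to give (13S)-7β,8β-epoxy-6β,13-dihydroxylabdan-15,16-olide F3.
- Cp2TiCl2/Mn in THF (trivalent titanium, radical opening at C8 with loss of a methyl hydrogen) gives (13S)-6β,7β,13-trihydroxylabd-8(17)-en-15,16-olide F4.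
- MnO2 in CH2Cl2 oxidizes only the allylic 7-OH to give (13S)-6β,13-dihydroxy-7-oxolabd-8(17)-en-15,16-olide F5.
- RhCl3·3H2O in EtOH at 70 °C moves the exocyclic double bond into conjugation in the ring and gives 14.

**Further compounds**

F1 | step 3 | (2R,5R)-2-tert-butyl-5-{2-[(1R,2R,4aS,8aS)-2-hydroxy-2,5,5,8a-tetramethyldecahydronaphthalen-1-yl]ethyl}-1,3-dioxolan-4-one | C[C@@]1(O)CC[C@H]2C(C)(C)CCC[C@]2(C)[C@H]1CC[C@H]3O[C@@H](C(C)(C)C)OC3=O
F2 | step 4 | ethyl 2-[(2R,4S)-2-tert-butyl-4-{2-[(1S,4aS,8aS)-5,5,8a-trimethyl-2-methylidenedecahydronaphthalen-1-yl]ethyl}-5-oxo-1,3-dioxolan-4-yl]acetate | C=C1CC[C@H]2C(C)(C)CCC[C@]2(C)[C@H]1CC[C@@]3(CC(=O)OCC)O[C@@H](C(C)(C)C)OC3=O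
F3 | step 7 | (13S)-7β,8β-epoxy-6β,13-dihydroxylabdan-15,16-olide | C[C@]12O[C@H]1[C@@H](O)[C@H]3C(C)(C)CCC[C@]3(C)[C@H]2CC[C@@]4(O)COC(=O)C4
F4 | step 7 | (13S)-6β,7β,13-trihydroxylabd-8(17)-en-15,16-olide | C=C1[C@H](CC[C@@]3(O)COC(=O)C3)[C@@]2(C)CCCC(C)(C)[C@@H]2[C@H](O)[C@@H]1O
F5 | step 7 | (13S)-6β,13-dihydroxy-7-oxolabd-8(17)-en-15,16-olide | C=C1[C@H](CC[C@@]3(O)COC(=O)C3)[C@@]2(C)CCCC(C)(C)[C@@H]2[C@H](O)C1=O
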